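The cyclobutane is cut (C1' bearing the CH2 link, C2' the isopropenyl group, C3' the gem-dimethyl carbon, C4' the ring CH2) across C2'–C3' and C1'–C4', into isobutylene and a C1'=C2' enoate. One photochemical [2+2] step under a chiral Lewis acid makes both bonds, closes the four-membered ring and fixes C2'. Its precursor is 5,5-dimethylfuran-2(5H)-one, whose carbonyl carbon later becomes the CH2 link and whose O–CMe2 carbon the isopropenyl group. The cis lactone is unmasked to the trans aldehyde, joined by reductive alkylation to C6 of a chromanone ester built from phloroglucinol, and C6 is then made quaternary by asymmetric dearomative prenylation.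

Key step: step 3

Assumption: the sense of induction of two of the chiral catalysts (oxazaborolidine in step 3, prolinol silyl ether in step 8) is taken from the usual shielding models; if either favours the other face, its mirror image is to be used with no other change. For the diphosphine ligand in step 14, the enantiomer that gives 26 is meant.

Step 1
Reactants: 1 2-methylbut-3-yn-2-ol
Product: 2 4-hydroxy-4-methylpent-2-ynoic acid
Conditions: n-BuLi (2.1 equiv), THF, −78 °C; CO2 (g), −78 → 0 °C; aq. HCl
Reagents that add atoms: carbon dioxide, O=C=O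
Why: Carboxylation of a lithium acetylide: the O,C-dilithio derivative should take up CO2 at the acetylide carbon, and any carbonate formed at the alkoxide is lost again on acidification.

Step 2
Reactants: 2 4-hydroxy-4-methylpent-2-ynoic acid
Product: 4 5,5-dimethylfuran-2(5H)-one, via (Z)-4-hydroxy-4-methylpent-2-enoic acid 3 (not isolated)
Conditions: H2 (1 atm), Pd/CaCO3 poisoned with Pb(OAc)2, quinoline, EtOAc, 25 °C; then HCl (cat.), 25 °C
Reagents that add atoms: none
Why: cis-Semihydrogenation of the alkyne places the tertiary hydroxyl and the carboxyl group on the same side of the alkene, so that acid-catalysed lactonisation to the butenolide should follow readily.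

Step 3
Reactants: 4 5,5-dimethylfuran-2(5H)-one; 5 isobutylene
Product: 6 (1S,5S)-4,4,6,6-tetramethyl-3-oxabicyclo[3.2.0]heptan-2-one
Conditions: 5 (10 equiv), oxazaborolidine from (S)-α,α-bis(3,5-dimethylphenyl)prolinol and 2,4,6-trifluorophenylboronic acid (60 mol%), AlBr3 (50 mol%), CH2Cl2, −75 °C, hν (λ = 300 nm)
Reagents that add atoms: none
Why: Proposed new method: binding of the oxazaborolidine–AlBr3 Lewis acid to the lactone carbonyl of 4 should move the π–π* band of the enoate to longer wavelength, so that at 300 nm only the chiral complex absorbs; after intersystem crossing (helped by the bromine atoms) its triplet adds 5 stepwise through a 1,4-biradical, the closest known reaction type being the chiral oxazaborolidine–AlBr3 mediated intermolecular [2+2] photocycloaddition of cyclic enones with alkenes (a lactone carbonyl binds the same Lewis acid in the known intramolecular coumarin case). The first bond joins the CH2 terminus of 5 to the α-carbon C1 (future C1'–C4'), and the cyclobutane then closes by radical–radical combination between the β-carbon C5 and the tertiary radical centre (future C2'–C3'). C5, the future C2', is set by the catalyst, whose aryl group covers one face of the bound butenolide so that the alkene enters from the open face; C1 follows because the five-membered lactone only accepts a cis ring fusion. The step needs head-to-tail regiochemistry and face control: the first is secured by the substrate, since the β-carbon is neopentyl-like next to C4 and the unhindered alkene CH2 should therefore attack the α-carbon and leave a tertiary radical; the second is secured by the low temperature, by keeping the oxazaborolidine in slight excess over AlBr3 (no free AlBr3 to polymerise 5) and by irradiating where the free lactone is transparent.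

Step 4
Reactants: 6 (1S,5S)-4,4,6,6-tetramethyl-3-oxabicyclo[3.2.0]heptan-2-one
Product: 7 [(1S,2S)-2-(2-hydroxypropan-2-yl)-3,3-dimethylcyclobutyl]methanol
Conditions: LiAlH4, THF, 0 → 25 °C; H2O, aq. NaOH work-up
Reagents that add atoms: none
Why: Hydride reduction of the lactone should give the cis diol without touching either ring stereocentre.

Step 5
Reactants: 7 [(1S,2S)-2-(2-hydroxypropan-2-yl)-3,3-dimethylcyclobutyl]methanol
Product: 9 [(1S,2R)-3,3-dimethyl-2-(prop-1-en-2-yl)cyclobutyl]methyl acetate, via primary monoacetate 8 (not isolated)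
Conditions: AcCl (1.05 equiv), pyridine, CH2Cl2, −20 °C; then POCl3 (3 equiv), 0 → 25 °C
Reagents that add atoms: acetyl chloride, CC(Cl)=O
Why: The primary hydroxyl is acetylated selectively, and the tertiary dichlorophosphate then undergoes pyridine-mediated E2 elimination toward a methyl hydrogen, because no free cation is formed (no cyclobutylcarbinyl ring expansion) and the exocyclic tetrasubstituted alkene would suffer allylic strain against the C3' methyl groups.

Step 6
Reactants: 9 [(1S,2R)-3,3-dimethyl-2-(prop-1-en-2-yl)cyclobutyl]methyl acetate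
Product: 10 [(1S,2R)-3,3-dimethyl-2-(prop-1-en-2-yl)cyclobutyl]methanol
Conditions: K2CO3 (0.2 equiv), MeOH, 25 °C
Reagents that add atoms: none
Why: Base-catalysed transesterification with methanol should free the primary alcohol without affecting the alkene or the ring.

Step 7
Reactants: 10 [(1S,2R)-3,3-dimethyl-2-(prop-1-en-2-yl)cyclobutyl]methanol
Product: 12 (1R,2R)-3,3-dimethyl-2-(prop-1-en-2-yl)cyclobutane-1-carbaldehyde, via cis aldehyde 11 (not isolated)
Conditions: IBX (1.5 equiv), EtOAc, 75 °C; filter; then DBU (0.2 equiv), 25 °C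
Reagents that add atoms: none
Why: IBX oxidation gives the cis aldehyde, and base-mediated enolisation at C1' should then equilibrate it to the trans isomer, which is expected to be the more stable one because formyl and isopropenyl no longer eclipse; this sets C1'.

Step 8
Reactants: 13 phloroglucinol; 14 (E)-hex-2-enal
Product: 16 (4R)-4-propylchromane-2,5,7-triol, via (3R)-3-(2,4,6-trihydroxyphenyl)hexanal 15 (not isolated)
Conditions: 13 (3 equiv), (S)-2-[diphenyl(trimethylsilyloxy)methyl]pyrrolidine (20 mol%), PhCO2H (20 mol%), MeCN, 0 °C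
Reagents that add atoms: none
Why: Iminium-catalysed Friedel–Crafts conjugate addition followed by hemiacetal closure: the arene should add to the face of the (E)-iminium ion not covered by the CPh2(OSiMe3) group, which sets the (R) centre, and the threefold symmetry of 13 removes any question of position.

Step 9
Reactants: 16 (4R)-4-propylchromane-2,5,7-triol
Product: 17 (4R)-5,7-dihydroxy-4-propyl-3,4-dihydro-2H-chromen-2-one
Conditions: Ag2CO3 on Celite (3 equiv), toluene, 90 °C
Reagents that add atoms: none
Why: Ag2CO3 on Celite oxidises lactols to lactones under neutral conditions, and the meta-trihydroxy ring cannot form a quinone and should therefore survive.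

Step 10
Reactants: 17 (4R)-5,7-dihydroxy-4-propyl-3,4-dihydro-2H-chromen-2-one
Product: 19 (4R)-2-oxo-4-propyl-7-{[tri(propan-2-yl)silyl]oxy}-3,4-dihydro-2H-chromen-5-yl 3-methylbut-2-enoate, via 7-O-silyl ether 18 (not isolated)
Conditions: (i-Pr)3SiCl (1.05 equiv), imidazole, CH2Cl2/DMF, 0 °C; then 3-methylbut-2-enoyl chloride (1.2 equiv), pyridine, DMAP (cat.), 0 → 25 °C
Reagents that add atoms: chlorotri(propan-2-yl)silane, CC(C)[Si](Cl)(C(C)C)C(C)C; 3-methylbut-2-enoyl chloride, CC(C)=CC(Cl)=O
Why: The bulky silyl chloride should take the unhindered 7-OH (5-OH sits next to C4a and the propyl-bearing C4), so that only O5 is left for esterification; this is what later decides which oxygen closes the chromanone ring.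

Step 11
Reactants: 19 (4R)-2-oxo-4-propyl-7-{[tri(propan-2-yl)silyl]oxy}-3,4-dihydro-2H-chromen-5-yl 3-methylbut-2-enoate
Product: 21 angular tricyclic lactone 7-O-silyl ether (chromanone ring closed on O5), via ortho-acylphenol 20 (not isolated)
Conditions: Bi(OTf)3 (10 mol%), dry toluene, 100 °C
Reagents that add atoms: none
Why: Fries rearrangement should move the acyl group to C6, the only free position ortho to O5, and the freed phenol then adds to the enone (oxa-Michael, 6-endo-trig) to give the 2,2-dimethylchroman-4-one; as O7 is silylated, only O5 can close the ring.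

Step 12
Reactants: 21 angular tricyclic lactone 7-O-silyl ether
Product: 23 methyl (3R)-3-(5,7-dihydroxy-2,2-dimethyl-4-oxo-3,4-dihydro-2H-chromen-8-yl)hexanoate, via silylated methyl ester 22 (not isolated)
Conditions: NaOMe (2.5 equiv), MeOH, 0 → 25 °C; AcOH, 0 °C
Reagents that add atoms: methanol, CO
Why: Methoxide opens the aryl lactone by transesterification (driven by release of the phenoxide) and cleaves the aryl silyl ether, which is activated by the ortho carbonyl group; in the phenoxide form retro-oxa-Michael opening of the chromanone is disfavoured, so the ring oxygen should stay where step 11 placed it.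

Step 13
Reactants: 23 methyl (3R)-3-(5,7-dihydroxy-2,2-dimethyl-4-oxo-3,4-dihydro-2H-chromen-8-yl)hexanoate; 12 (1R,2R)-3,3-dimethyl-2-(prop-1-en-2-yl)cyclobutane-1-carbaldehyde
Product: 25 methyl (3R)-3-[6-{[(1S,2R)-3,3-dimethyl-2-(prop-1-en-2-yl)cyclobutyl]methyl}-5,7-dihydroxy-2,2-dimethyl-4-oxo-3,4-dihydro-2H-chromen-8-yl]hexanoate, via ortho-quinone methide 24 (not isolated)
Conditions: 12 (1.2 equiv), L-proline (20 mol%), diethyl 2,6-dimethyl-1,4-dihydropyridine-3,5-dicarboxylate (1.3 equiv), CH2Cl2/EtOH, 25 °C
Reagents that add atoms: none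
Why: Three-component reductive alkylation: C6, the only free ring CH and flanked by two hydroxyls, condenses with the aldehyde (Knoevenagel type) to an ortho-quinone methide that is reduced at once by hydride transfer from the dihydropyridine, and C1' keeps its trans arrangement because that is the thermodynamic one even if the aldehyde epimerises through its enamine.

Step 14
Reactants: 25 methyl (3R)-3-[6-{[(1S,2R)-3,3-dimethyl-2-(prop-1-en-2-yl)cyclobutyl]methyl}-5,7-dihydroxy-2,2-dimethyl-4-oxo-3,4-dihydro-2H-chromen-8-yl]hexanoate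
Product: 26 methyl (3R)-3-[(6R)-6-{[(1S,2R)-3,3-dimethyl-2-(prop-1-en-2-yl)cyclobutyl]methyl}-5-hydroxy-2,2-dimethyl-6-(3-methylbut-2-en-1-yl)-4,7-dioxo-3,4,6,7-tetrahydro-2H-chromen-8-yl]hexanoate
Conditions: Pd2(dba)3·CHCl3 (2.5 mol%), trans-N,N'-bis(2-diphenylphosphinobenzoyl)cyclohexane-1,2-diamine (7.5 mol%, the enantiomer that delivers the (6R) product), tert-butyl 3-methylbut-2-en-1-yl carbonate (1.2 equiv), THF, 0 °C
Reagents that add atoms: tert-butyl 3-methylbut-2-en-1-yl carbonate, CC(C)=CCOC(=O)OC(C)(C)C
Why: Tsuji–Trost asymmetric allylic alkylation with dearomatisation: the phenoxide should attack the π-prenyl complex of divalent palladium through C6 (the less hindered carbon between two oxygens) at the CH2 terminus, the chiral pocket of the ligand choosing the face of the planar nucleophile and so the (6R) centre, while O-allylation is reversible and the product is held as a stable vinylogous acid.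

Step 15
Reactants: 26 methyl ester of the target
Product: 27 (3R)-3-[(6R)-6-{[(1S,2R)-3,3-dimethyl-2-(prop-1-en-2-yl)cyclobutyl]methyl}-5-hydroxy-2,2-dimethyl-6-(3-methylbut-2-en-1-yl)-4,7-dioxo-3,4,6,7-tetrahydro-2H-chromen-8-yl]hexanoic acid (CNP0358381.1)
Conditions: LiOH (3 equiv), THF/H2O, 0 → 25 °C; 1 M HCl to pH 3, 0 °C
Reagents that add atoms: lithium hydroxide, [Li+].[OH-]
Why: Saponification of the unhindered methyl ester; the dearomatised core is protected as its enolate in base, and the free acid cannot lactonise because C7 is now a ketone.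

Compound list
1 | 2-methylbut-3-yn-2-ol | CC(C)(O)C#C | starting material
2 | 4-hydroxy-4-methylpent-2-ynoic acid | CC(C)(O)C#CC(=O)O | intermediate
3 | (Z)-4-hydroxy-4-methylpent-2-enoic acid (not isolated) | CC(C)(O)/C=C\C(=O)O | intermediate
4 | 5,5-dimethylfuran-2(5H)-one | CC1(C)C=CC(=O)O1 | intermediate
5 | isobutylene (2-methylpropene) | C=C(C)C | starting material
6 | (1S,5S)-4,4,6,6-tetramethyl-3-oxabicyclo[3.2.0]heptan-2-one (cis-fused) | CC1(C)OC(=O)[C@H]2CC(C)(C)[C@@H]12 | intermediate
7 | [(1S,2S)-2-(2-hydroxypropan-2-yl)-3,3-dimethylcyclobutyl]methanol (cis) | OC[C@H]1CC(C)(C)[C@H]1C(C)(C)O | intermediate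
8 | [(1S,2S)-2-(2-hydroxypropan-2-yl)-3,3-dimethylcyclobutyl]methyl acetate (not isolated) | CC(=O)OC[C@H]1CC(C)(C)[C@H]1C(C)(C)O | intermediate
9 | [(1S,2R)-3,3-dimethyl-2-(prop-1-en-2-yl)cyclobutyl]methyl acetate (cis) | CC(=O)OC[C@H]1CC(C)(C)[C@H]1C(C)=C | intermediate
10 | [(1S,2R)-3,3-dimethyl-2-(prop-1-en-2-yl)cyclobutyl]methanol (cis) | OC[C@H]1CC(C)(C)[C@H]1C(C)=C | intermediate
11 | (1S,2R)-3,3-dimethyl-2-(prop-1-en-2-yl)cyclobutane-1-carbaldehyde (cis, not isolated) | O=C[C@H]1CC(C)(C)[C@H]1C(C)=C | intermediate
12 | (1R,2R)-3,3-dimethyl-2-(prop-1-en-2-yl)cyclobutane-1-carbaldehyde (trans) | O=C[C@@H]1CC(C)(C)[C@H]1C(C)=C | intermediate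
13 | phloroglucinol (benzene-1,3,5-triol) | Oc1cc(O)cc(O)c1 | starting material
14 | (E)-hex-2-enal | CCC/C=C/C=O | starting material
15 | (3R)-3-(2,4,6-trihydroxyphenyl)hexanal (not isolated) | CCC[C@H](CC=O)c1c(O)cc(O)cc1O | intermediate
16 | (4R)-4-propylchromane-2,5,7-triol (lactol, both anomers at C2) | CCC[C@@H]1CC(O)Oc2cc(O)cc(O)c12 | intermediate
17 | (4R)-5,7-dihydroxy-4-propyl-3,4-dihydro-2H-chromen-2-one | CCC[C@@H]1CC(=O)Oc2cc(O)cc(O)c12 | intermediate
18 | (4R)-5-hydroxy-4-propyl-7-{[tri(propan-2-yl)silyl]oxy}-3,4-dihydro-2H-chromen-2-one (not isolated) | CCC[C@@H]1CC(=O)Oc2cc(O[Si](C(C)C)(C(C)C)C(C)C)cc(O)c12 | intermediate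
19 | (4R)-2-oxo-4-propyl-7-{[tri(propan-2-yl)silyl]oxy}-3,4-dihydro-2H-chromen-5-yl 3-methylbut-2-enoate | CCC[C@@H]1CC(=O)Oc2cc(O[Si](C(C)C)(C(C)C)C(C)C)cc(OC(=O)C=C(C)C)c12 | intermediate
20 | (4R)-5-hydroxy-6-(3-methylbut-2-enoyl)-4-propyl-7-{[tri(propan-2-yl)silyl]oxy}-3,4-dihydro-2H-chromen-2-one (not isolated) | CCC[C@@H]1CC(=O)Oc2cc(O[Si](C(C)C)(C(C)C)C(C)C)c(C(=O)C=C(C)C)c(O)c12 | intermediate
21 | angular tricyclic lactone 7-O-silyl ether: the dihydrocoumarin of 18 (4R, propyl at C4) carrying a 2,2-dimethylchroman-4-one ring fused through O5 (ring oxygen) and C6 (carbonyl carbon), OSi(i-Pr)3 at C7, H at C8 | CCC[C@@H]1CC(=O)Oc2cc(O[Si](C(C)C)(C(C)C)C(C)C)c3C(=O)CC(C)(C)Oc3c12 | intermediate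
22 | methyl (3R)-3-(7-hydroxy-2,2-dimethyl-4-oxo-5-{[tri(propan-2-yl)silyl]oxy}-3,4-dihydro-2H-chromen-8-yl)hexanoate (not isolated) | CCC[C@H](CC(=O)OC)c1c(O)cc(O[Si](C(C)C)(C(C)C)C(C)C)c2C(=O)CC(C)(C)Oc12 | intermediate
23 | methyl (3R)-3-(5,7-dihydroxy-2,2-dimethyl-4-oxo-3,4-dihydro-2H-chromen-8-yl)hexanoate | CCC[C@H](CC(=O)OC)c1c(O)cc(O)c2C(=O)CC(C)(C)Oc12 | intermediate
24 | ortho-quinone methide from 23 and 12: C6 carries the exocyclic =CH–[(1S,2R)-cyclobutyl] group, C7 is a ketone (alkene geometry not fixed, not isolated) | CCC[C@H](CC(=O)OC)C1=C2OC(C)(C)CC(=O)C2=C(O)C(=C[C@@H]3CC(C)(C)[C@H]3C(C)=C)C1=O | intermediate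
25 | methyl (3R)-3-[6-{[(1S,2R)-3,3-dimethyl-2-(prop-1-en-2-yl)cyclobutyl]methyl}-5,7-dihydroxy-2,2-dimethyl-4-oxo-3,4-dihydro-2H-chromen-8-yl]hexanoate | CCC[C@H](CC(=O)OC)c1c(O)c(C[C@@H]3CC(C)(C)[C@H]3C(C)=C)c(O)c2C(=O)CC(C)(C)Oc12 | intermediate
26 | methyl (3R)-3-[(6R)-6-{[(1S,2R)-3,3-dimethyl-2-(prop-1-en-2-yl)cyclobutyl]methyl}-5-hydroxy-2,2-dimethyl-6-(3-methylbut-2-en-1-yl)-4,7-dioxo-3,4,6,7-tetrahydro-2H-chromen-8-yl]hexanoate | C=C(C)[C@H]1[C@H](C[C@]2(CC=C(C)C)C(=O)C([C@H](CCC)CC(=O)OC)=C3OC(C)(C)CC(=O)C3=C2O)CC1(C)C | intermediate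
27 | (3R)-3-[(6R)-6-{[(1S,2R)-3,3-dimethyl-2-(prop-1-en-2-yl)cyclobutyl]methyl}-5-hydroxy-2,2-dimethyl-6-(3-methylbut-2-en-1-yl)-4,7-dioxo-3,4,6,7-tetrahydro-2H-chromen-8-yl]hexanoic acid (CNP0358381.1) | C=C(C)[C@H]1[C@H](C[C@]2(CC=C(C)C)C(=O)C([C@H](CCC)CC(=O)O)=C3OC(C)(C)CC(=O)C3=C2O)CC1(C)C | target

Total step count: 15. Longest linear sequence: 10 steps (steps 1–7, then 13–15); the chromanone branch (steps 8–12) joins at step 13.

Steps most likely to fail

Step 3. The photoreaction may run outside the chiral complex if the lactone carbonyl binds the Lewis acid weakly or the absorption shift is small, which would give poor face selectivity. Head-to-head addition and cationic oligomerisation of isobutylene are further ways to lose material. Fallback (known chemistry): 4 and 5 are irradiated in acetone as solvent and triplet sensitiser (Pyrex filter, −20 °C), the established mode for butenolide–alkene [2+2] cycloaddition, to give racemic cis-4,4,6,6-tetramethyl-3-oxabicyclo[3.2.0]heptan-2-one F1. The enantiomers are then separated by preparative chromatography on a chiral stationary phase (cellulose tris(3,5-dimethylphenylcarbamate)), and the (1S,5S) enantiomer rejoins the route as 6.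

Step 14. Face discrimination at C6 of the planar phenoxide may be insufficient, and O-allylation or attack at the substituted allyl terminus may compete. Fallback: 25 is C-prenylated without chiral control as its dianion (prenyl bromide, NaOMe, MeOH, 0 °C), the classical alkylative dearomatisation of acylphloroglucinols. This should give 26 together with the C6 epimer of 26 F2; the two are diastereomers and are separated by chromatography, and 26 rejoins the route.

Step 11. The acyl group may migrate to C8 (para to O5) instead of C6, or the silyl ether may be lost under the Lewis acid, which would remove the control over which oxygen closes the ring. Fallback: unprotected 17 is annulated directly with 3-methylbut-2-enoic acid in P2O5/MeSO3H at 70 °C (Friedel–Crafts acylation at C6, then oxa-Michael closure). This should give the angular tricyclic lactone with free 7-OH F3 together with the linear tricyclic lactone closed on O7 F4. After chromatographic separation, F3 is opened with NaOMe in MeOH to give 23, where the route is rejoined.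

Further compounds
F1 | step 3 | racemic cis-4,4,6,6-tetramethyl-3-oxabicyclo[3.2.0]heptan-2-one (6 and its enantiomer, 1:1) | CC1(C)OC(=O)[C@H]2CC(C)(C)[C@@H]12.CC1(C)OC(=O)[C@@H]2CC(C)(C)[C@H]12
F2 | step 14 | C6 epimer of 26 ((6S) at the quaternary carbon, all other centres as in 26) | C=C(C)[C@H]1[C@H](C[C@@]2(CC=C(C)C)C(=O)C([C@H](CCC)CC(=O)OC)=C3OC(C)(C)CC(=O)C3=C2O)CC1(C)C
F3 | step 11 | angular tricyclic lactone with free 7-OH (21 without the silyl group; chromanone ring oxygen on C5, 4R) | CCC[C@@H]1CC(=O)Oc2cc(O)c3C(=O)CC(C)(C)Oc3c12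
F4 | step 11 | linear tricyclic lactone (chromanone ring oxygen on C7, free 5-OH, 4R) | CCC[C@@H]1CC(=O)Oc2cc3OC(C)(C)CC(=O)c3c(O)c12
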